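The ratio of the fractions of free monomer left at the last reading, east over south-west, is 2.31, and the ratio of their charges, south-west over east, is 2.20. So I work with the fraction left and not with the fraction made.

| flask | free monomer | initiator | remark | time |
|---|---|---|---|---|
| east | 0.10 M | 5 mM | run made earlier |  |
| north | 0.14 M | 5 mM | run made earlier |  |
| south-west | 0.22 M | 5 mM | run made earlier |  |
| Friday's | 0.10 M | 5.0 mM | a closed flask charged with all of it at once and left for 10 d | 10 d |
| Tuesday's | 0.10 M (fed, over 8.00 d) | 5.0 mM | a stirred flask in which free monomer is dosed at a steady rate over 8.00 d without added volume, worked up at 10 d | 10 d |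
| Wednesday's | 0.10 M | 5.0 mM | a single well-mixed tank run continuously and read at steady state, 10 d in it on average |  |

| run | time / d | monomer in chains / % |
|---|---|---|
| east | 0.833 | 55.5 |
| east | 1.25 | 54.5 |
| east | 1.67 | 54.4 |
| east | 3.00 | 55.7 |
| east | 4.00 | 54.8 |
| east | 6.00 | 56.1 |
| east | 10.0 | 54.4 |
| north | 0.625 | 64.6 |
| north | 1.67 | 68.9 |
| north | 3.00 | 68.2 |
| north | 5.00 | 69.0 |
| north | 8.00 | 68.5 |
| north | 10.0 | 66.4 |
| north | 12.0 | 67.8 |
| south-west | 1.04 | 78.1 |
| south-west | 1.67 | 78.9 |
| south-west | 2.00 | 80.5 |
| south-west | 3.00 | 80.4 |
| south-west | 5.00 | 79.2 |
| south-west | 8.00 | 79.7 |
| south-west | 12.0 | 80.3 |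

(scatter of a reading: 1 percentage point)

- the stated concentrations are those of everything mixed, before any reaction; amounts are the same in each set-up
- the feed brings no volume worth counting
- the earlier runs were made in a closed, stirred flask

- the set-up with the highest amount of monomer in chains at the outlet or at the end, in percent of the free monomer put in ("none" if the first two lie within 2 percentage points) (Friday's / Tuesday's / Wednesday's / none)
- amount of monomer in chains at the outlet or at the end, in percent of the free monomer put in, Friday's
- amount of monomer in chains at the outlet or at the end, in percent of the free monomer put in, Tuesday's
- amount of monomer in chains at the outlet or at the end, in percent of the free monomer put in, Wednesday's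

My first guess is a single first-order step each way, which holds the fraction left the same at any charge. It fails: east leaves 45.6 %, north 32.2 % and south-west 19.7 %. Multiplying each fraction by its charge gives 0.0456 M, 0.0451 M and 0.0433 M. Is that spread real? East and south-west differ by 1 percentage point of the south-west charge, and one reading scatters by 1 point, so I take the mean. This is the remainder R, the free monomer still standing when a run at 5 mM initiator stops rising, 0.0447 M. The field calls it the equilibrium monomer concentration. The share in chains is then one minus R over the charge, which gives my estimate for Friday's, 55.3 %.

But has each flask arrived? North's first reading, 64.6 % at 0.625 d, lies short of its last, 67.8 %. If that gap shrinks exponentially, its rate is roughly 4.89 d⁻¹, though this rests on one reading. Tuesday's feed stops at 8.00 d, which leaves 2.00 d, or 9.78 decay times, so I expect Friday's value there too. Wednesday's tank is the harder objection, since fresh charge keeps entering it. With 10 d on average in it, and if north's rate holds there too, the gap that remains is one part in 49.9, which gives 54.2 %. That is 1.1 points short, inside the margin of 2 points.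

The forecast gives 55.2 % for Friday's, 55.2 % for Tuesday's and 54 % for Wednesday's, so its answer is none. Its ground is that “about 0.045 M stays free, whatever the charge”. It reads the same plateaus as I do, so its closeness to my values checks nothing.

    free monomer + initiator → living end + monomer in chains (k = 0.0520 M⁻¹ min⁻¹)
    free monomer + living end → monomer in chains + living end, rate k2*[living end]*[free monomer] (k = 0.760 M⁻¹ min⁻¹)
    monomer in chains + living end → free monomer + living end, rate k3*[living end] as long as [monomer in chains] is above zero (k = 0.0340 min⁻¹)

The flask gives 55.3 % for Friday's, 55.3 % for Tuesday's and 54.3 % for Wednesday's, so the answer is none, and dosing gains Tuesday's nothing over Friday's. In Tuesday's flask free monomer peaks at 0.0470 M, about half of the whole charge. My remainder 0.0447 M over Friday's charge 0.10 M leaves 55.3 % in chains, and over 0.113 M, the charge at which Friday's answer has moved by 5 points, it gives 60.4 %.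

The data were computed with made-up constants; the scatter is artificial.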